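**Strategy.** Everything rests on cutting three bonds around the central ring-fusion methine C-z: O-A–C-z, C-z–C-y and O-B–CMe2 (O-A and O-B are the 4-oxygens of quinolinones A and B). The feature exploited is that C-x, the methine carrying the 2-methylprop-1-enyl group on C3 of quinolinone A, sits next to C-y, whose CMe2–O-B arm in pyran ring B is a second such alkene in disguise; C-x can therefore start as a prochiral carbon bearing two identical alkenes. A 3-(dialkenylmethyl)-4-hydroxyquinolinone and a 3-formyl-4-hydroxyquinolinone condense to an aryloxymethylene dione, whose oxadiene captures one alkene, closing pyran rings A and B and setting all three stereocentres under chiral Brønsted acid control.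

Key step: step 6

Labels: quinolinone A is the 1-methylquinolin-2-one whose C3 is bonded to C-x; quinolinone B is the one whose C3 is bonded to C-z. C-y is the ring-fusion CH bonded to C-x, C-z and CMe2. Pyran ring A = O-A, C4(A), C3(A), C-x, C-y, C-z. Pyran ring B = O-B, C4(B), C3(B), C-z, C-y, CMe2. The target SMILES corresponds to C-x S, C-y S, C-z R: H at C-y and C-z cis, and the alkenyl group on C-x trans to the CMe2 carbon on C-y.

Assumption: the sense of induction of the chiral acid cannot be predicted with confidence. The enantiomer of the acid that proves to favour 14 is used in step 6.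

Remarks on the chemistry:
- A chloroiminium (POCl3/DMF) formylation of a 4-hydroxyquinolin-2-one would exchange the 4-OH for chloride. The formyl group of 12 is therefore introduced through the enaminone.
- The aldehyde 12 is used as the free formyl-enol and not as a halide- or sulfonate-activated derivative. Such activation places the leaving group on C4 of the ring and would lead to O-arylation at the wrong carbon.
- A chiral Cu(OTf)2/bisoxazoline Lewis acid (divalent copper) is not chosen. Compound 12 is a β-oxo-enol that would bind the metal as a chelate and liberate strong acid, which could cyclise the 4-OH of 9 onto one of its alkenes.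
- Compound 9 is made and handled only under basic or near-neutral conditions and under argon, because its CH is doubly allylic.

Step 1
Reactants: 1 3-methylbut-2-enal; 2 diethyl malonate
Product: 3 diethyl 2-(3-methylbut-2-en-1-ylidene)propanedioate
Conditions: TiCl4, pyridine, THF, 0 °C to rt
Reagents that add atoms: none
Why: The titanium tetrachloride/pyridine variant of the Knoevenagel condensation is reliable for enolisable enals and should give the dienyl malonate without self-condensation of the aldehyde; no stereocentre is formed.

Step 2
Reactants: 3 diethyl 2-(3-methylbut-2-en-1-ylidene)propanedioate; 4 2-methylprop-1-enylmagnesium bromide (commercial THF solution)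
Product: 5 diethyl 2-(2,6-dimethylhepta-2,5-dien-4-yl)propanedioate
Conditions: CuI (10 mol%), THF, −40 to 0 °C; aq. NH4Cl
Reagents that add atoms: none
Why: Copper-catalysed conjugate (1,4) addition of an alkenyl Grignard reagent to an alkylidene malonate should occur at the carbon next to the malonate because the δ-carbon is fully substituted, and the new CH (later C-x) carries two identical alkenyl groups and is not a stereocentre.

Step 3
Reactants: 5 diethyl 2-(2,6-dimethylhepta-2,5-dien-4-yl)propanedioate
Product: 6 ethyl 5-methyl-3-(2-methylprop-1-en-1-yl)hex-4-enoate
Conditions: LiCl, H2O, DMSO, 150 °C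
Reagents that add atoms: none
Why: Krapcho dealkoxycarbonylation removes one ester group under neutral conditions, so no acid is present that could isomerise or hydrate the skipped diene.

Step 4
Reactants: 6 ethyl 5-methyl-3-(2-methylprop-1-en-1-yl)hex-4-enoate; 7 N-methylisatoic anhydride
Product: 9 3-(2,6-dimethylhepta-2,5-dien-4-yl)-4-hydroxy-1-methylquinolin-2(1H)-one, via keto ester 8 (not isolated)
Conditions: LiN(SiMe3)2 (2.2 equiv), THF, −78 °C; then 7, −78 to 50 °C; AcOH
Reagents that add atoms: none
Why: C-acylation of the ester lithium enolate at the anhydride carbonyl of 7, loss of CO2 and lactamisation of the freed N-methylaniline nitrogen onto the ester (isatoic anhydride annulation to 4-hydroxyquinolin-2-ones) should build quinolinone A under basic conditions that leave the diene untouched.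

Step 5
Reactants: 10 4-hydroxy-1-methylquinolin-2(1H)-one
Product: 12 3-formyl-4-hydroxy-1-methylquinolin-2(1H)-one, via enaminone 11 (not isolated)
Conditions: DMF-DMA, toluene, 60 °C; then 1 M aq. HCl, THF, rt
Reagents that add atoms: N,N-dimethylformamide dimethyl acetal, COC(OC)N(C)C; water, O
Why: Aminomethylenation of the nucleophilic C3 position followed by mild acid hydrolysis of the push–pull enaminone should give the formyl-enol without the 4-OH to 4-Cl exchange that a Vilsmeier–Haack formylation would cause.

Step 6
Reactants: 9 3-(2,6-dimethylhepta-2,5-dien-4-yl)-4-hydroxy-1-methylquinolin-2(1H)-one; 12 3-formyl-4-hydroxy-1-methylquinolin-2(1H)-one (1.2 equiv, added slowly)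
Product: 14 target CNP0210533.1 (C-x S; C-y S; C-z R), via aryloxymethylene dione 13 (not isolated)
Conditions: 3,3'-bis(2,4,6-triisopropylphenyl)-1,1'-binaphthyl-2,2'-diyl hydrogen phosphate (10 mol%, of the handedness that gives 14), 5 Å molecular sieves, toluene, 40 °C, argon
Reagents that add atoms: none
Why: Proposed new method: the acid should catalyse hemiacetal formation between the 4-OH of 9 and the formyl carbon of 12 and its dehydration to 13, an ortho-quinone-methide-like 1-oxadiene (O-B=C4–C3=C-z, held s-cis by the ring) which, hydrogen-bonded to the chiral phosphate, adds across one of the two 2-methylprop-1-enyl groups in an asynchronous inverse-demand oxa-[4+2] process, C-y bonding to C-z and the tertiary alkene carbon to O-B. The closest known reaction types are the chiral Brønsted acid catalysed condensation of salicylaldehydes with hydroxy-alkenes to alkoxy ortho-quinone methides that undergo intramolecular oxa-Diels–Alder reaction, and the domino Knoevenagel/intramolecular hetero-Diels–Alder reaction of alkylidene 1,3-dicarbonyl compounds with tethered trisubstituted alkenes; new here are the enolic oxygen nucleophile and the choice between two enantiotopic alkenes. Pyran ring B is the six-membered ring of the cycloaddition itself (C-z–C-y and O-B–CMe2 bonds), whereas pyran ring A is the tether ring, closed by the C-z–C-y bond in a 6-exo-trig sense once the condensation has made the O-A–C-z bond. The flat four-atom tether (O-A, C4 and C3 of quinolinone A, C-x) allows only the folded endo transition state and so sets H at C-z and C-y cis; allylic 1,3-strain holds the C-x–H bond in the plane of the reacting alkene so that the spectator alkenyl group ends trans to the CMe2 carbon; the absolute configuration of all three centres follows from which enantiotopic alkene the chiral acid complex selects. The step needs O- and not C-attack of 9 (C3 is substituted and hindered, so no Knoevenagel pathway exists), the ketone and not the lactam carbonyl of 13 as the diene terminus (the enone is the more electron-poor oxadiene and the alkene isomers of 13 interconvert), and a catalysed rate above the background promoted by the acidic aldehyde 12, helped by its slow addition; every unproductive condensation is reversible and only the cycloaddition is irreversible.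

**Compound list**

1 | 3-methylbut-2-enal | CC(C)=CC=O | starting material
2 | diethyl malonate | CCOC(=O)CC(=O)OCC | starting material
3 | diethyl 2-(3-methylbut-2-en-1-ylidene)propanedioate | CCOC(=O)C(=CC=C(C)C)C(=O)OCC | intermediate
4 | 2-methylprop-1-enylmagnesium bromide | CC(C)=C[Mg]Br | starting material
5 | diethyl 2-(2,6-dimethylhepta-2,5-dien-4-yl)propanedioate | CCOC(=O)C(C(C=C(C)C)C=C(C)C)C(=O)OCC | intermediate
6 | ethyl 5-methyl-3-(2-methylprop-1-en-1-yl)hex-4-enoate | CCOC(=O)CC(C=C(C)C)C=C(C)C | intermediate
7 | N-methylisatoic anhydride (1-methyl-2H-3,1-benzoxazine-2,4(1H)-dione) | CN1C(=O)OC(=O)c2ccccc12 | starting material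
8 | ethyl 5-methyl-2-[2-(methylamino)benzoyl]-3-(2-methylprop-1-en-1-yl)hex-4-enoate (present as its lithium enolate; configuration at C2 not defined) | CCOC(=O)C(C(C=C(C)C)C=C(C)C)C(=O)c1ccccc1NC | intermediate (not isolated)
9 | 3-(2,6-dimethylhepta-2,5-dien-4-yl)-4-hydroxy-1-methylquinolin-2(1H)-one | CC(C)=CC(C=C(C)C)c1c(O)c2ccccc2n(C)c1=O | intermediate
10 | 4-hydroxy-1-methylquinolin-2(1H)-one | Cn1c(=O)cc(O)c2ccccc12 | starting material
11 | 3-[(dimethylamino)methylidene]-1-methylquinoline-2,4(1H,3H)-dione (alkene geometry not defined) | CN(C)C=C1C(=O)c2ccccc2N(C)C1=O | intermediate (not isolated)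
12 | 3-formyl-4-hydroxy-1-methylquinolin-2(1H)-one | Cn1c(=O)c(C=O)c(O)c2ccccc12 | intermediate
13 | 3-({[3-(2,6-dimethylhepta-2,5-dien-4-yl)-1-methyl-2-oxo-1,2-dihydroquinolin-4-yl]oxy}methylidene)-1-methylquinoline-2,4(1H,3H)-dione (alkene geometry not defined; the reactive isomer has the aryloxy group on the lactam side) | CC(C)=CC(C=C(C)C)c1c(OC=C2C(=O)c3ccccc3N(C)C2=O)c2ccccc2n(C)c1=O | intermediate (not isolated)
14 | target CNP0210533.1: quinolinone A fused at C3/C4 to pyran ring A and quinolinone B fused at C3/C4 to pyran ring B, the two pyrans sharing the cis-fused C-y–C-z bond, 2-methylprop-1-enyl on C-x, gem-dimethyl on the carbon between C-y and O-B; C-x S, C-y S, C-z R | CC(C)=C[C@@H]1c2c(c3ccccc3n(C)c2=O)O[C@H]2c3c(c4ccccc4n(C)c3=O)OC(C)(C)[C@@H]12 | target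

**Step count and risks**

Total steps: 6. Longest linear sequence: 5 (steps 1, 2, 3, 4 and 6); step 5 is a one-step side branch.

Risk 1, step 6 (the new method). Three processes may spoil it:
- weak discrimination between the two enantiotopic alkenes, because a cycloaddition promoted by the acidic aldehyde runs beside the one in the chiral acid complex;
- acid-mediated ring closure of the free 4-OH of 9 onto one of its own alkenes before the condensation;
- ring closure through the lactam oxygen in place of the ketone oxygen.

The fallback uses known chemistry and forms pyran ring A by a different cycloaddition. It sets out from 10 and 1. Their condensation in refluxing pyridine (domino Knoevenagel condensation/oxa-6π-electrocyclisation) should give 2,2,6-trimethyl-2H-pyrano[3,2-c]quinolin-5(6H)-one F1. Heating F1 (melt or refluxing 1,2-dichlorobenzene) reopens part of it to the ortho-quinone methide. This adds through O-A and C-x across the pyran double bond (C-z=C-y) of a second molecule, the hetero-Diels–Alder mode by which such pyranoquinolinones are known to dimerise. The cis-fused adduct of the required relative configuration would be separated from diastereomers by chromatography. It is racemic, that is 14 together with the mirror-image cycloadduct F2. Preparative HPLC on a chiral stationary phase would remove F2, and the fallback comes back to the route at 14.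

Risk 2, step 2. Copper-mediated 1,6-addition at the far end of the dienyl acceptor, or sluggish transfer of the hindered alkenyl group, may compete with 1,4-addition. The fallback sets out from 1. Knoevenagel condensation with Meldrum's acid (2,2-dimethyl-1,3-dioxane-4,6-dione; pyridine, CH2Cl2) should give 2,2-dimethyl-5-(3-methylbut-2-en-1-ylidene)-1,3-dioxane-4,6-dione F3. Addition of 4 without copper (THF, −78 °C) is charge-controlled and should go to the alkylidene carbon, giving 5-(2,6-dimethylhepta-2,5-dien-4-yl)-2,2-dimethyl-1,3-dioxane-4,6-dione F4. Heating F4 in ethanol/pyridine with Cu powder (cat.) opens the dioxanedione and decarboxylates the half-ester. The fallback comes back to the route at 6, so step 3 is bypassed as well.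

Risk 3, step 4. C-acylation of the β-branched enolate may be incomplete, the amide base may attack the anhydride, or the lactamisation may stall at the keto ester. The fallback sets out from 6. Saponification (LiOH, THF/H2O) gives 5-methyl-3-(2-methylprop-1-en-1-yl)hex-4-enoic acid F5. 1-Chloro-N,N,2-trimethylprop-1-en-1-amine converts it under neutral conditions into 5-methyl-3-(2-methylprop-1-en-1-yl)hex-4-enoyl chloride F6. This acylates methyl 2-(methylamino)benzoate (pyridine, CH2Cl2) to methyl 2-{methyl[5-methyl-3-(2-methylprop-1-en-1-yl)hex-4-enoyl]amino}benzoate F7. Intramolecular Claisen (Dieckmann-type) condensation with KN(SiMe3)2 in THF closes the 4-hydroxyquinolin-2-one, and the fallback comes back to the route at 9.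

Further compounds
F1 | step 6 | 2,2,6-trimethyl-2H-pyrano[3,2-c]quinolin-5(6H)-one | CC1(C)C=Cc2c(O1)c1ccccc1n(C)c2=O
F2 | step 6 | mirror-image cycloadduct (enantiomer of 14; C-x R, C-y R, C-z S) | CC(C)=C[C@H]1c2c(c3ccccc3n(C)c2=O)O[C@@H]2c3c(c4ccccc4n(C)c3=O)OC(C)(C)[C@H]12
F3 | step 2 | 2,2-dimethyl-5-(3-methylbut-2-en-1-ylidene)-1,3-dioxane-4,6-dione | CC(C)=CC=C1C(=O)OC(C)(C)OC1=O
F4 | step 2 | 5-(2,6-dimethylhepta-2,5-dien-4-yl)-2,2-dimethyl-1,3-dioxane-4,6-dione | CC(C)=CC(C=C(C)C)C1C(=O)OC(C)(C)OC1=O
F5 | step 4 | 5-methyl-3-(2-methylprop-1-en-1-yl)hex-4-enoic acid | CC(C)=CC(CC(=O)O)C=C(C)C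
F6 | step 4 | 5-methyl-3-(2-methylprop-1-en-1-yl)hex-4-enoyl chloride | CC(C)=CC(CC(=O)Cl)C=C(C)C
F7 | step 4 | methyl 2-{methyl[5-methyl-3-(2-methylprop-1-en-1-yl)hex-4-enoyl]amino}benzoate | COC(=O)c1ccccc1N(C)C(=O)CC(C=C(C)C)C=C(C)C
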